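**Retrosynthetic overview**

1. Target 23 ⇐ double senecioylation of diol 21 ⇐ C7 α-alkenylation and C9 Rubottom hydroxylation of 8-ketone 16 ⇐ ketalisation and dissolving-metal reduction of cis-decalin-3,8-dione 13.
2. 13 ⇐ ring A closed in one operation on ring B: the acyl radical at the aldehyde carbon C3 of keto aldehyde 11 adds to ethylene (C2–C3), and the new C1 radical closes on the enone carbon C10 (C1–C10).
3. Enabling feature: the ring A carbonyl C3 and the ring B carbonyl C8 stand 1,6 through C2–C1–C10–C9 (a dissonant pattern). C3 and the β-carbon C10 of the ring B enone C8(=O)–C9=C10 are both acceptor carbons, so they are joined through ethylene by polarity reversal of C3.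
4. 11 ⇐ allylic oxidation and redox adjustment of acid 7 ⇐ Ireland–Claisen rearrangement of propanoate 4 (C4–C5 bond, C4 and quaternary C5) ⇐ CBS reduction of 3-methylcyclohex-2-en-1-one 1.
5. Ring order: ring B is the starting carbocycle; ring A is formed in step 8; the C9 and C7 substituents come last.

Key step: step 8

Remark: positions follow eremophilane numbering (decalin C1–C10; ring A = C1–C5, C10; ring B = C5–C10; methyls on C4 and C5; isopropenyl on C7; ketone C8; ester oxygens on C3 and C9). β is the face of the C5 methyl group, and the target is (3R,4R,5R,7R,9R,10S).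

**Route**

Step 1
Reactants: 1 3-methylcyclohex-2-en-1-one
Product: 2 (R)-3-methylcyclohex-2-en-1-ol
Conditions: (S)-2-methyl-CBS-oxazaborolidine (10 mol %), catecholborane, toluene, −78 °C
Reagents that add atoms: none
Why: Corey–Bakshi–Shibata reduction; the oxazaborolidine–borane complex binds the ketone with the alkenyl arm as the large substituent and delivers hydride to one face, which should set the R carbinol centre.

Step 2
Reactants: 2 (R)-3-methylcyclohex-2-en-1-ol; 3 propanoic anhydride
Product: 4 (1R)-3-methylcyclohex-2-en-1-yl propanoate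
Conditions: (EtCO)2O, Et3N, DMAP (cat.), CH2Cl2, 0 °C to rt
Reagents that add atoms: propanoic anhydride, CCC(=O)OC(=O)CC
Why: DMAP-catalysed acylation of a secondary allylic alcohol; the stereocentre is not touched.

Step 3
Reactants: 4 (1R)-3-methylcyclohex-2-en-1-yl propanoate
Product: 7 (2R)-2-[(1S)-1-methylcyclohex-2-en-1-yl]propanoic acid, via silyl ketene acetal 5 (not isolated), via trimethylsilyl ester 6 (not isolated)
Conditions: LiN(i-Pr)2, THF/DMPU, −78 °C; TMSCl; −78 to 50 °C; then 1 M HCl, rt
Reagents that add atoms: none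
Why: Ireland–Claisen rearrangement: deprotonation in THF/DMPU should give the (Z)-silyl ketene acetal, the suprafacial [3,3] shift delivers the new C4–C5 bond to the ring face that carried the ester oxygen (quaternary C5 by 1,3-chirality transfer from the R carbinol), and the boat-like transition state usual for cyclohex-2-enyl esters, with the ketene-acetal methyl turned away from the ring, sets C4.

Step 4
Reactants: 7 (2R)-2-[(1S)-1-methylcyclohex-2-en-1-yl]propanoic acid
Product: 8 methyl (2R)-2-[(1S)-1-methylcyclohex-2-en-1-yl]propanoate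
Conditions: MeI, K2CO3, DMF, rt
Reagents that add atoms: iodomethane, CI
Why: SN2 O-methylation of the carboxylate; no stereocentre is involved.

Step 5
Reactants: 8 methyl (2R)-2-[(1S)-1-methylcyclohex-2-en-1-yl]propanoate
Product: 9 methyl (2R)-2-[(1S)-1-methyl-4-oxocyclohex-2-en-1-yl]propanoate
Conditions: Rh2(cap)4 (dirhodium tetrakis(caprolactamate), 1 mol %), t-BuOOH, K2CO3 (0.5 equiv), CH2Cl2, rt
Reagents that add atoms: tert-butyl hydroperoxide, CC(C)(C)OO
Why: Allylic C–H oxidation to the enone; C8 is the only allylic methylene because the other allylic carbon, C5, is quaternary.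

Step 6
Reactants: 9 methyl (2R)-2-[(1S)-1-methyl-4-oxocyclohex-2-en-1-yl]propanoate
Product: 10 (4S)-4-[(2R)-1-hydroxypropan-2-yl]-4-methylcyclohex-2-en-1-ol (mixture of C1 epimers)
Conditions: (i-Bu)2AlH (4 equiv), CH2Cl2, −78 to 0 °C; Rochelle salt work-up
Reagents that add atoms: none
Why: Hydride reduction: the ester goes to the primary alcohol and the enone is reduced 1,2 to the allylic alcohol, whose configuration does not matter because step 7 oxidises it back.

Step 7
Reactants: 10 (4S)-4-[(2R)-1-hydroxypropan-2-yl]-4-methylcyclohex-2-en-1-ol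
Product: 11 (2R)-2-[(1S)-1-methyl-4-oxocyclohex-2-en-1-yl]propanal
Conditions: Dess–Martin periodinane (2.5 equiv), NaHCO3, CH2Cl2, 0 °C to rt
Reagents that add atoms: none
Why: Dess–Martin oxidation of both alcohols under bicarbonate buffer, mild enough to keep the α-stereocentre C4 of the aldehyde.

Step 8
Reactants: 11 (2R)-2-[(1S)-1-methyl-4-oxocyclohex-2-en-1-yl]propanal; 12 ethylene
Product: 13 cis-fused 4β,5β-dimethyl-10βH-decalin-3,8-dione, (4R,5S,10R)
Conditions: (n-Bu4N)4[W10O32] (2 mol %), ethylene (30 bar), MeCN (0.01 M), 390 nm LEDs, 10 °C, pressure photoreactor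
Reagents that add atoms: ethylene, C=C
Why: Proposed new method: photoexcited decatungstate abstracts the aldehyde hydrogen of 11, the nucleophilic acyl radical at C3 adds to ethylene (C2–C3 bond), the resulting primary C1 radical closes on C10 of the enone (C1–C10 bond), and the electrophilic α-keto radical at C9 takes the hydrogen back from the reduced polyoxometalate, which closes the catalytic cycle. The closest known reaction types are the decatungstate-photocatalysed hydroacylation of alkenes with aliphatic aldehydes and tin- or silane-mediated tandem acyl-radical addition/cyclisation; a three-component version with ethylene as a two-carbon linchpin onto a tethered enone has not been shown. Ring A closes by a polarity-matched 6-exo-trig radical conjugate addition of the alkyl radical to the enone. The only new stereocentre, C10, is controlled by the tether: the chain on quaternary C5 can reach only the enone face on which it stands, so H-10 ends cis to the C5 methyl (cis-decalin), and C4 is not touched under the neutral conditions. The step needs capture of the acyl radical by ethylene faster than loss of CO and faster than bimolecular addition to an enone, which ethylene pressure, high dilution, low temperature and the hindered, C5-flanked position of C10 should secure; it also needs ring closure before a second ethylene adds, which the tethered activated acceptor should secure. Light of 390 nm is absorbed by the catalyst only, so the enone–ethylene [2+2] photocycloaddition should not compete.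

Step 9
Reactants: 13 cis-fused 4β,5β-dimethyl-10βH-decalin-3,8-dione
Product: 14 8,8-ethylenedioxy-4β,5β-dimethyl-10βH-decalin-3-one
Conditions: TMSOCH2CH2OTMS (1.1 equiv), TMSOTf (5 mol %), CH2Cl2, −78 °C
Reagents that add atoms: 1,2-bis(trimethylsilyloxy)ethane, C[Si](C)(C)OCCO[Si](C)(C)C
Why: Silyl-transfer ketalisation at low temperature should be selective for the unhindered C8 ketone, because a ketal at C3 would place an oxygen 1,3-diaxial to the C5 methyl and next to the C4 methyl.

Step 10
Reactants: 14 8,8-ethylenedioxy-4β,5β-dimethyl-10βH-decalin-3-one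
Product: 16 3α-hydroxy-4β,5β-dimethyl-10βH-decalin-8-one, via hydroxy ketal 15 (not isolated)
Conditions: Li, NH3(l)/THF, t-BuOH, −78 °C; NH4Cl; then 1 M HCl, THF, rt
Reagents that add atoms: water, O
Why: Dissolving-metal (Birch-type) reduction of the C3 ketone should give the thermodynamically preferred equatorial 3α-alcohol (hydride reagents would approach away from the axial C5 methyl and give the axial epimer), and the acidic work-up hydrolyses the dioxolane.

Step 11
Reactants: 16 3α-hydroxy-4β,5β-dimethyl-10βH-decalin-8-one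
Product: 18 3α,9β-bis(tert-butyldimethylsilyloxy)-4β,5β-dimethyl-10βH-decalin-8-one, via bis-silyl enol ether 17 (not isolated)
Conditions: TBSOTf (2.5 equiv), Et3N, CH2Cl2, 0 °C to rt; crude, then mCPBA, NaHCO3, hexane/CH2Cl2, −15 to 0 °C
Reagents that add atoms: tert-butyldimethylsilyl trifluoromethanesulfonate, CC(C)(C)[Si](C)(C)OS(=O)(=O)C(F)(F)F; 3-chloroperoxybenzoic acid, OOC(=O)c1cccc(Cl)c1
Why: Rubottom oxidation: TBSOTf/Et3N silylates the C3 hydroxyl and should enolise the ketone towards C9, as cis-fused 2-decalones with an angular methyl (the ring system of 5β-3-keto steroids) do; the peracid then attacks the enol ether from the convex β face, anti to the C10–C1 bond, and silyl migration gives the 9β-silyloxy ketone.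

Step 12
Reactants: 18 3α,9β-bis(tert-butyldimethylsilyloxy)-4β,5β-dimethyl-10βH-decalin-8-one; 19 2-bromopropene
Product: 20 3α,9β-bis(tert-butyldimethylsilyloxy)-10βH-eremophil-11-en-8-one (7β-isopropenyl)
Conditions: LiN(SiMe3)2 (2.2 equiv), Pd2(dba)3 (2.5 mol %), P(t-Bu)3 (6 mol %), toluene/THF, rt; AcOH, −78 °C
Reagents that add atoms: 2-bromopropene, CC(Br)=C
Why: Palladium-catalysed α-alkenylation of a ketone enolate: the base deprotonates the only α-methylene (C7), oxidative addition of the bromide to zerovalent palladium and reductive elimination form the C7–C11 bond, the product rests as its dienolate, and cold acetic acid protonates it at C7 to keep the alkene out of conjugation; C7 is epimerisable and the equatorial 7β isomer is the thermodynamically preferred one.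

Step 13
Reactants: 20 3α,9β-bis(tert-butyldimethylsilyloxy)-10βH-eremophil-11-en-8-one
Product: 21 3α,9β-dihydroxy-10βH-eremophil-11-en-8-one
Conditions: HF·pyridine, pyridine/THF, 0 °C to rt
Reagents that add atoms: none
Why: Fluoride cleavage of both silyl ethers under buffered, non-basic conditions, which should avoid migration of the isopropenyl double bond into conjugation and α-ketol shift.

Step 14
Reactants: 21 3α,9β-dihydroxy-10βH-eremophil-11-en-8-one; 22 3-methylbut-2-enoyl chloride
Product: 23 3α,9β-bis(3-methylbut-2-enoyloxy)-10βH-eremophil-11-en-8-one, (3R,4R,5R,7R,9R,10S) (CNP0264508.1)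
Conditions: 3-methylbut-2-enoyl chloride (3 equiv), pyridine, DMAP (cat.), CH2Cl2, 0 °C to rt
Reagents that add atoms: 3-methylbut-2-enoyl chloride, CC(C)=CC(Cl)=O
Why: DMAP-catalysed acylation of both secondary alcohols; C7 and C9, both α to the ketone, already hold their thermodynamically preferred equatorial configurations, so the mild base should not change them.

**Compound list**

1 | 3-methylcyclohex-2-en-1-one | CC1=CC(=O)CCC1 | starting material
2 | (R)-3-methylcyclohex-2-en-1-ol | CC1=C[C@H](O)CCC1 | intermediate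
3 | propanoic anhydride | CCC(=O)OC(=O)CC | starting material
4 | (1R)-3-methylcyclohex-2-en-1-yl propanoate | CCC(=O)O[C@H]1C=C(C)CCC1 | intermediate
5 | (Z)-1-{[(1R)-3-methylcyclohex-2-en-1-yl]oxy}-1-(trimethylsilyloxy)prop-1-ene (methyl cis to OSiMe3) | C/C=C(\O[Si](C)(C)C)O[C@H]1C=C(C)CCC1 | intermediate
6 | trimethylsilyl (2R)-2-[(1S)-1-methylcyclohex-2-en-1-yl]propanoate | C1CC[C@@](C)(C=C1)[C@@H](C)C(=O)O[Si](C)(C)C | intermediate
7 | (2R)-2-[(1S)-1-methylcyclohex-2-en-1-yl]propanoic acid | C1CC[C@@](C)(C=C1)[C@@H](C)C(=O)O | intermediate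
8 | methyl (2R)-2-[(1S)-1-methylcyclohex-2-en-1-yl]propanoate | C1CC[C@@](C)(C=C1)[C@@H](C)C(=O)OC | intermediate
9 | methyl (2R)-2-[(1S)-1-methyl-4-oxocyclohex-2-en-1-yl]propanoate | O=C1CC[C@@](C)(C=C1)[C@@H](C)C(=O)OC | intermediate
10 | (4S)-4-[(2R)-1-hydroxypropan-2-yl]-4-methylcyclohex-2-en-1-ol (C1 epimers) | OC1CC[C@@](C)(C=C1)[C@@H](C)CO | intermediate
11 | (2R)-2-[(1S)-1-methyl-4-oxocyclohex-2-en-1-yl]propanal | O=C1CC[C@@](C)(C=C1)[C@@H](C)C=O | intermediate
12 | ethylene | C=C | starting material
13 | cis-fused 4β,5β-dimethyl-10βH-decalin-3,8-dione, (4R,5S,10R) | O=C1CC[C@@]2(C)[C@H](CCC(=O)[C@@H]2C)C1 | intermediate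
14 | 8,8-ethylenedioxy-4β,5β-dimethyl-10βH-decalin-3-one | O1CCOC12CC[C@@]3(C)[C@H](CCC(=O)[C@@H]3C)C2 | intermediate
15 | 8,8-ethylenedioxy-4β,5β-dimethyl-10βH-decalin-3α-ol | O1CCOC12CC[C@@]3(C)[C@H](CC[C@@H](O)[C@@H]3C)C2 | intermediate
16 | 3α-hydroxy-4β,5β-dimethyl-10βH-decalin-8-one | O=C1CC[C@@]2(C)[C@H](CC[C@@H](O)[C@@H]2C)C1 | intermediate
17 | 3α,8-bis(tert-butyldimethylsilyloxy)-4β,5β-dimethyl-10βH-decal-8(9)-ene | C1C[C@@]2(C)[C@H](CC[C@@H](O[Si](C)(C)C(C)(C)C)[C@@H]2C)C=C1O[Si](C)(C)C(C)(C)C | intermediate
18 | 3α,9β-bis(tert-butyldimethylsilyloxy)-4β,5β-dimethyl-10βH-decalin-8-one | C1C[C@@]2(C)[C@H](CC[C@@H](O[Si](C)(C)C(C)(C)C)[C@@H]2C)[C@@H](O[Si](C)(C)C(C)(C)C)C1=O | intermediate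
19 | 2-bromopropene | CC(Br)=C | starting material
20 | 3α,9β-bis(tert-butyldimethylsilyloxy)-10βH-eremophil-11-en-8-one | C=C(C)[C@H]1C[C@@]2(C)[C@H](CC[C@@H](O[Si](C)(C)C(C)(C)C)[C@@H]2C)[C@@H](O[Si](C)(C)C(C)(C)C)C1=O | intermediate
21 | 3α,9β-dihydroxy-10βH-eremophil-11-en-8-one | C=C(C)[C@H]1C[C@@]2(C)[C@H](CC[C@@H](O)[C@@H]2C)[C@@H](O)C1=O | intermediate
22 | 3-methylbut-2-enoyl chloride | CC(C)=CC(Cl)=O | starting material
23 | 3α,9β-bis(3-methylbut-2-enoyloxy)-10βH-eremophil-11-en-8-one, (3R,4R,5R,7R,9R,10S) | C=C(C)[C@H]1C[C@@]2(C)[C@H](CC[C@@H](OC(=O)C=C(C)C)[C@@H]2C)[C@@H](OC(=O)C=C(C)C)C1=O | target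

**Step count and risks**

Total step count: 14. Longest linear sequence: 14 steps (from 1).

Steps most likely to fail:

1. Step 8 (proposed new method). The acyl radical may lose carbon monoxide or add to the enone of a second molecule before ethylene captures it, and ethylene may add twice before ring closure. Fallback, from 11 back to 13, with the two bonds made one after the other by known reactions: CH2=CHMgBr/CeCl3 at −78 °C should add to the aldehyde only and give (4S)-4-[(2R)-3-hydroxypent-4-en-2-yl]-4-methylcyclohex-2-en-1-one F1. Dess–Martin oxidation gives the vinyl ketone (4S)-4-methyl-4-[(2R)-3-oxopent-4-en-2-yl]cyclohex-2-en-1-one F2. NaI/TMSCl in wet MeCN adds HI to the unhindered vinyl ketone to give (4S)-4-[(2R)-5-iodo-3-oxopentan-2-yl]-4-methylcyclohex-2-en-1-one F3. Bu3SnH/AIBN in benzene at 80 °C under slow addition then closes ring A by the same 6-exo radical conjugate addition and returns to 13.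

2. Step 3. Incomplete (Z)-selectivity in the enolisation, or competition between chair-like and boat-like transition states at the newly forming quaternary centre, may erode the C4/C5 diastereoselection. Fallback, from 2 back to 7, with C4 set by an auxiliary instead of by the rearrangement: acetylation of 2 gives (1R)-3-methylcyclohex-2-en-1-yl acetate F4. Its Ireland–Claisen rearrangement, which creates only C5 by chirality transfer, gives 2-[(1R)-1-methylcyclohex-2-en-1-yl]acetic acid F5. Pivaloyl mixed anhydride and lithiated (R)-4-benzyloxazolidin-2-one give (4R)-4-benzyl-3-{2-[(1R)-1-methylcyclohex-2-en-1-yl]acetyl}-1,3-oxazolidin-2-one F6. Evans methylation (NaN(SiMe3)2, MeI, −78 °C) gives (4R)-4-benzyl-3-{(2R)-2-[(1S)-1-methylcyclohex-2-en-1-yl]propanoyl}-1,3-oxazolidin-2-one F7. LiOH/H2O2 cleavage returns to 7.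

3. Step 12. Coupling of the hindered enolate may be slow, a second alkenylation may occur, and the base may move the new double bond into conjugation with the ketone. Fallback, from 18 back to 20, by aldol chemistry instead of cross-coupling: LiN(i-Pr)2 then acetone at −78 °C gives the aldol 3α,9β-bis(tert-butyldimethylsilyloxy)-7-(2-hydroxypropan-2-yl)-4β,5β-dimethyl-10βH-decalin-8-one F8. Dehydration with SOCl2/pyridine gives the conjugated 3α,9β-bis(tert-butyldimethylsilyloxy)-10βH-eremophil-7(11)-en-8-one F9. Deconjugation through the extended enolate (KN(SiMe3)2, THF, then AcOH at −78 °C, kinetic protonation at C7) returns to 20.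

**Further compounds**

F1 | step 8 | (4S)-4-[(2R)-3-hydroxypent-4-en-2-yl]-4-methylcyclohex-2-en-1-one (carbinol epimers) | O=C1CC[C@@](C)(C=C1)[C@@H](C)C(O)C=C
F2 | step 8 | (4S)-4-methyl-4-[(2R)-3-oxopent-4-en-2-yl]cyclohex-2-en-1-one | O=C1CC[C@@](C)(C=C1)[C@@H](C)C(=O)C=C
F3 | step 8 | (4S)-4-[(2R)-5-iodo-3-oxopentan-2-yl]-4-methylcyclohex-2-en-1-one | O=C1CC[C@@](C)(C=C1)[C@@H](C)C(=O)CCI
F4 | step 3 | (1R)-3-methylcyclohex-2-en-1-yl acetate | CC(=O)O[C@H]1C=C(C)CCC1
F5 | step 3 | 2-[(1R)-1-methylcyclohex-2-en-1-yl]acetic acid | C1CC[C@@](C)(C=C1)CC(=O)O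
F6 | step 3 | (4R)-4-benzyl-3-{2-[(1R)-1-methylcyclohex-2-en-1-yl]acetyl}-1,3-oxazolidin-2-one | C1CC[C@@](C)(C=C1)CC(=O)N1[C@H](Cc2ccccc2)COC1=O
F7 | step 3 | (4R)-4-benzyl-3-{(2R)-2-[(1S)-1-methylcyclohex-2-en-1-yl]propanoyl}-1,3-oxazolidin-2-one | C1CC[C@@](C)(C=C1)[C@@H](C)C(=O)N1[C@H](Cc2ccccc2)COC1=O
F8 | step 12 | 3α,9β-bis(tert-butyldimethylsilyloxy)-7-(2-hydroxypropan-2-yl)-4β,5β-dimethyl-10βH-decalin-8-one | CC(C)(O)C1C[C@@]2(C)[C@H](CC[C@@H](O[Si](C)(C)C(C)(C)C)[C@@H]2C)[C@@H](O[Si](C)(C)C(C)(C)C)C1=O
F9 | step 12 | 3α,9β-bis(tert-butyldimethylsilyloxy)-10βH-eremophil-7(11)-en-8-one | CC(C)=C1C[C@@]2(C)[C@H](CC[C@@H](O[Si](C)(C)C(C)(C)C)[C@@H]2C)[C@@H](O[Si](C)(C)C(C)(C)C)C1=O
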